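**Retrosynthetic overview**
1. Target 23 is a (1E,3S)-1,3-diarylbut-1-ene with two identical 7-methoxy-2,2-dimethyl-2H-chromen-6-yl groups. The styrene C=C is traced back (dehydration, then reduction) to the (S)-1,3-diarylbutan-1-one 19.
2. Key disconnection of 19: the aryl–C3 bond, made by an intermolecular asymmetric conjugate (Michael-type) addition of arylboronic acid 13 to the aryl (E)-propenyl ketone 18 under rhodium/(R)-BINAP catalysis. This sets the only stereocentre.
3. Both 13 and 18 come from one aryl bromide, 8: bromine–lithium exchange and borate quench for 13; magnesium insertion, crotonaldehyde addition, then MnO2 for 18.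
4. Ring order: the benzene rings are bought (paeonol). Each pyran ring is closed before the union (Kabbe aldol/oxa-Michael annulation to chromanone 6, reduction, dehydration to the chromene). No ring is formed after the key step.

Assumption: the sense of induction follows the established BINAP–rhodium model for acyclic (E)-enones ((S)-BINAP gives (R)-3-arylbutanoyl products from crotonyl acceptors), so (R)-BINAP is used to obtain (S)-19.

**Route**

Step 1
Reactants: 1 1-(2-hydroxy-4-methoxyphenyl)ethanone (paeonol); 2 N-bromosuccinimide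
Product: 3 1-(5-bromo-2-hydroxy-4-methoxyphenyl)ethanone
Conditions: NBS (1.05 equiv), MeCN, 0 °C to rt
Reagents that add atoms: N-bromosuccinimide 2, O=C1CCC(=O)N1Br
Why: Electrophilic aromatic bromination of the doubly activated ring goes to C5 (para to OH, ortho to OMe) in preference to the crowded C3 between the two oxygens; no stereocentre is formed.

Step 2
Reactants: 3 1-(5-bromo-2-hydroxy-4-methoxyphenyl)ethanone; 4 acetone
Product: 6 6-bromo-7-methoxy-2,2-dimethylchroman-4-one, via enone 5 (not isolated)
Conditions: acetone (5 equiv), pyrrolidine (1 equiv), MeOH, rt then 60 °C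
Reagents that add atoms: acetone 4, CC(C)=O
Why: Kabbe condensation, in which a pyrrolidine-mediated crossed aldol condensation with acetone gives enone 5 and the phenol then closes the pyranone by intramolecular oxa-Michael addition, fixing the ring fusion at the former acetyl position; no stereocentre.

Step 3
Reactants: 6 6-bromo-7-methoxy-2,2-dimethylchroman-4-one
Product: 7 6-bromo-7-methoxy-2,2-dimethylchroman-4-ol (racemic)
Conditions: NaBH4, MeOH, 0 °C to rt
Reagents that add atoms: none
Why: Hydride reduction of the aryl ketone; the new carbinol centre is racemic and is removed in the next step.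

Step 4
Reactants: 7 6-bromo-7-methoxy-2,2-dimethylchroman-4-ol (racemic)
Product: 8 6-bromo-7-methoxy-2,2-dimethyl-2H-chromene
Conditions: p-TsOH·H2O (5 mol%), toluene, reflux (Dean–Stark), 1 h
Reagents that add atoms: none
Why: Acid-catalysed E1 dehydration of the benzylic alcohol gives the conjugated 2H-chromene, the standard ending of 2,2-dimethylchromene syntheses, with water removed azeotropically; no stereocentre.

Step 5
Reactants: 8 6-bromo-7-methoxy-2,2-dimethyl-2H-chromene; 9 n-butyllithium; 10 triisopropyl borate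
Product: 13 (7-methoxy-2,2-dimethyl-2H-chromen-6-yl)boronic acid, via aryllithium 11 (not isolated), via lithium borate 12 (not isolated)
Conditions: n-BuLi (1.05 equiv), THF, −78 °C; B(OiPr)3 (1.5 equiv), −78 °C to rt; aq NH4Cl, 0 °C; used promptly
Reagents that add atoms: triisopropyl borate, CC(C)OB(OC(C)C)OC(C)C; water, O
Why: Bromine–lithium exchange followed by borylation with a trialkyl borate and mild hydrolysis; exchange at −78 °C is far faster than ortho-lithiation and the chromene has no acidic allylic hydrogens.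

Step 6
Reactants: 8 6-bromo-7-methoxy-2,2-dimethyl-2H-chromene; 14 magnesium; 15 (E)-but-2-enal
Product: 17 (E)-1-(7-methoxy-2,2-dimethyl-2H-chromen-6-yl)but-2-en-1-ol (racemic), via aryl Grignard reagent 16 (not isolated)
Conditions: Mg turnings (1.3 equiv), I2 (cat.), THF, 45 °C; (E)-but-2-enal (1.1 equiv), −78 to 0 °C; aq NH4Cl; used crude
Reagents that add atoms: (E)-but-2-enal 15, C/C=C/C=O
Why: Magnesium insertion into the aryl bromide gives Grignard reagent 16, and copper-free Grignard addition to an enal goes 1,2 at the carbonyl with the (E)-alkene untouched; the racemic carbinol centre is oxidised away in the next step.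

Step 7
Reactants: 17 (E)-1-(7-methoxy-2,2-dimethyl-2H-chromen-6-yl)but-2-en-1-ol (racemic)
Product: 18 (E)-1-(7-methoxy-2,2-dimethyl-2H-chromen-6-yl)but-2-en-1-one
Conditions: activated MnO2 (15 equiv), CH2Cl2, rt
Reagents that add atoms: none
Why: Chemoselective MnO2 oxidation of a benzylic and allylic alcohol gives the (E)-aryl propenyl ketone without touching the chromene or isomerising the alkene.

Step 8
Reactants: 18 (E)-1-(7-methoxy-2,2-dimethyl-2H-chromen-6-yl)but-2-en-1-one; 13 (7-methoxy-2,2-dimethyl-2H-chromen-6-yl)boronic acid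
Product: 19 (S)-1,3-bis(7-methoxy-2,2-dimethyl-2H-chromen-6-yl)butan-1-one
Conditions: 13 (2.0 equiv), [Rh(OH)((R)-BINAP)]2 (1.5 mol%), dioxane/H2O 10:1, 40 °C
Reagents that add atoms: boronic acid 13, COc1cc2OC(C)(C)C=Cc2cc1B(O)O
Why: Rhodium-catalysed asymmetric conjugate (Michael-type, Hayashi–Miyaura) addition, in which the aryl–rhodium–(R)-BINAP species inserts the (E)-enone from the Si face of C-β and the rhodium enolate is hydrolysed, setting the (S) benzylic stereocentre.

Step 9
Reactants: 19 (S)-1,3-bis(7-methoxy-2,2-dimethyl-2H-chromen-6-yl)butan-1-one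
Product: 20 (3S)-1,3-bis(7-methoxy-2,2-dimethyl-2H-chromen-6-yl)butan-1-ol (mixture of C1 epimers)
Conditions: NaBH4, MeOH/THF, 0 °C to rt
Reagents that add atoms: none
Why: Hydride reduction of the ketone leaves the remote (3S) centre untouched, and the new C1 centre (about 1:1) is destroyed in the final step.

Step 10
Reactants: 20 (3S)-1,3-bis(7-methoxy-2,2-dimethyl-2H-chromen-6-yl)butan-1-ol (mixture of C1 epimers); 21 Burgess reagent
Product: 23 6,6'-[(1E,3S)-but-1-ene-1,3-diyl]bis(7-methoxy-2,2-dimethyl-2H-chromene), via sulfamate ester 22 (not isolated)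
Conditions: Burgess reagent (1.5 equiv), toluene, rt to 50 °C
Reagents that add atoms: none
Why: Burgess dehydration, in which sulfamate ester 22 undergoes thermal syn-elimination under neutral conditions and can only give the aryl-conjugated (E)-alkene (the other β-position is the aryl ipso carbon), leaving the acid-sensitive chromenes and the (S) centre untouched.

**Compound list**
1 | 1-(2-hydroxy-4-methoxyphenyl)ethanone (paeonol) | CC(=O)c1ccc(OC)cc1O | starting material
2 | N-bromosuccinimide | O=C1CCC(=O)N1Br | starting material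
3 | 1-(5-bromo-2-hydroxy-4-methoxyphenyl)ethanone | CC(=O)c1cc(Br)c(OC)cc1O | intermediate
4 | acetone | CC(C)=O | starting material
5 | 1-(5-bromo-2-hydroxy-4-methoxyphenyl)-3-methylbut-2-en-1-one (not isolated) | CC(C)=CC(=O)c1cc(Br)c(OC)cc1O | intermediate
6 | 6-bromo-7-methoxy-2,2-dimethylchroman-4-one | COc1cc2OC(C)(C)CC(=O)c2cc1Br | intermediate
7 | 6-bromo-7-methoxy-2,2-dimethylchroman-4-ol (racemic) | COc1cc2OC(C)(C)CC(O)c2cc1Br | intermediate
8 | 6-bromo-7-methoxy-2,2-dimethyl-2H-chromene | COc1cc2OC(C)(C)C=Cc2cc1Br | intermediate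
9 | n-butyllithium | [Li]CCCC | starting material
10 | triisopropyl borate | CC(C)OB(OC(C)C)OC(C)C | starting material
11 | (7-methoxy-2,2-dimethyl-2H-chromen-6-yl)lithium (not isolated) | COc1cc2OC(C)(C)C=Cc2cc1[Li] | intermediate
12 | lithium triisopropoxy(7-methoxy-2,2-dimethyl-2H-chromen-6-yl)borate (not isolated) | [Li+].COc1cc2OC(C)(C)C=Cc2cc1[B-](OC(C)C)(OC(C)C)OC(C)C | intermediate
13 | (7-methoxy-2,2-dimethyl-2H-chromen-6-yl)boronic acid | COc1cc2OC(C)(C)C=Cc2cc1B(O)O | intermediate
14 | magnesium (turnings) | [Mg] | starting material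
15 | (E)-but-2-enal (crotonaldehyde) | C/C=C/C=O | starting material
16 | (7-methoxy-2,2-dimethyl-2H-chromen-6-yl)magnesium bromide (not isolated) | COc1cc2OC(C)(C)C=Cc2cc1[Mg]Br | intermediate
17 | (E)-1-(7-methoxy-2,2-dimethyl-2H-chromen-6-yl)but-2-en-1-ol (racemic) | COc1cc2OC(C)(C)C=Cc2cc1C(O)/C=C/C | intermediate
18 | (E)-1-(7-methoxy-2,2-dimethyl-2H-chromen-6-yl)but-2-en-1-one | COc1cc2OC(C)(C)C=Cc2cc1C(=O)/C=C/C | intermediate
19 | (S)-1,3-bis(7-methoxy-2,2-dimethyl-2H-chromen-6-yl)butan-1-one | COc1cc2OC(C)(C)C=Cc2cc1C(=O)C[C@H](C)c1cc2C=CC(C)(C)Oc2cc1OC | intermediate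
20 | (3S)-1,3-bis(7-methoxy-2,2-dimethyl-2H-chromen-6-yl)butan-1-ol (mixture of C1 epimers) | COc1cc2OC(C)(C)C=Cc2cc1C(O)C[C@H](C)c1cc2C=CC(C)(C)Oc2cc1OC | intermediate
21 | Burgess reagent, methyl N-(triethylammoniosulfonyl)carbamate inner salt | CC[N+](CC)(CC)S(=O)(=O)[N-]C(=O)OC | starting material
22 | triethylammonium (methoxycarbonyl){[(3S)-1,3-bis(7-methoxy-2,2-dimethyl-2H-chromen-6-yl)butoxy]sulfonyl}azanide (not isolated) | CC[NH+](CC)CC.COC(=O)[N-]S(=O)(=O)OC(C[C@H](C)c1cc2C=CC(C)(C)Oc2cc1OC)c1cc2C=CC(C)(C)Oc2cc1OC | intermediate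
23 | 6,6'-[(1E,3S)-but-1-ene-1,3-diyl]bis(7-methoxy-2,2-dimethyl-2H-chromene) | COc1cc2c(cc1/C=C/[C@H](C)c1cc3c(cc1OC)OC(C)(C)C=C3)C=CC(C)(C)O2 | target

**Totals**
Total step count: 10. Longest linear sequence: 9 steps (1, 2, 3, 4, 6, 7, 8, 9, 10); step 5 is a one-step branch from 8.

**Three steps most likely to fail, with fallbacks**

Step 5 (the electron-rich ortho-alkoxy boronic acid 13 may protodeboronate during hydrolysis and isolation). The fallback sets out from 8 and comes back at 19. Instead of lithiation and borate hydrolysis, a palladium-catalysed Miyaura borylation of 8 (bis(pinacolato)diboron, PdCl2(dppf), KOAc, dioxane, 85 °C) gives the chromatographically stable pinacol boronate 2-(7-methoxy-2,2-dimethyl-2H-chromen-6-yl)-4,4,5,5-tetramethyl-1,3,2-dioxaborolane F1. This is used directly in place of 13 in the conjugate addition to 18 ([Rh(OH)((R)-BINAP)]2, KOH (0.5 equiv), dioxane/H2O, 60 °C) to give 19.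

Step 8 (the hindered, electron-rich boronic acid may give low conversion or an ee below what is needed; a modest shortfall can be corrected by recrystallising 19). The fallback sets out from 8 and comes back at 19, replacing catalyst control by an auxiliary-controlled conjugate addition with separable diastereomers. (R)-4-Phenyloxazolidin-2-one is N-acylated (n-BuLi, (E)-but-2-enoyl chloride, THF, −78 °C) to (R)-3-[(E)-but-2-enoyl]-4-phenyloxazolidin-2-one F2. Bromide 8 is converted (Mg, THF) into Grignard reagent 16 as in step 6. With CuBr·SMe2 (20 mol%, THF/Me2S, −40 to −10 °C, then aqueous NH4Cl) 16 adds to the magnesium-chelated s-cis imide on the face anti to the phenyl group, giving (R)-3-[(S)-3-(7-methoxy-2,2-dimethyl-2H-chromen-6-yl)butanoyl]-4-phenyloxazolidin-2-one F3, which is purified to a single diastereomer by crystallisation or chromatography. Transamidation (MeNHOMe·HCl, AlMe3, CH2Cl2, 0 °C) gives the Weinreb amide (S)-N-methoxy-3-(7-methoxy-2,2-dimethyl-2H-chromen-6-yl)-N-methylbutanamide F4. Addition of a second portion of Grignard reagent 16 (THF, 0 °C, then aqueous NH4Cl) delivers ketone 19.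

Step 10 (ionisation of the very electron-rich benzylic sulfamate could lead to oligomers, cyclised by-products or some (Z)-alkene). The fallback sets out from 19, bypasses 20, and comes back at 23 without any cationic intermediate. Ketone 19 is deprotonated to its (Z)-enolate (KN(SiMe3)2, THF, −78 °C) and trapped with PhNTf2 to give the enol triflate (S,Z)-1,3-bis(7-methoxy-2,2-dimethyl-2H-chromen-6-yl)but-1-en-1-yl trifluoromethanesulfonate F5. Palladium-catalysed formate reduction (Pd(OAc)2, PPh3, HCO2H, Et3N, DMF, 60 °C) replaces the triflate by hydrogen with retention of alkene geometry, giving the (E)-alkene 23.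

**Further compounds**
F1 | step 5 | 2-(7-methoxy-2,2-dimethyl-2H-chromen-6-yl)-4,4,5,5-tetramethyl-1,3,2-dioxaborolane | COc1cc2OC(C)(C)C=Cc2cc1B1OC(C)(C)C(C)(C)O1
F2 | step 8 | (R)-3-[(E)-but-2-enoyl]-4-phenyloxazolidin-2-one | O=C1OC[C@@H](c2ccccc2)N1C(=O)/C=C/C
F3 | step 8 | (R)-3-[(S)-3-(7-methoxy-2,2-dimethyl-2H-chromen-6-yl)butanoyl]-4-phenyloxazolidin-2-one | O=C1OC[C@@H](c2ccccc2)N1C(=O)C[C@H](C)c1cc2C=CC(C)(C)Oc2cc1OC
F4 | step 8 | (S)-N-methoxy-3-(7-methoxy-2,2-dimethyl-2H-chromen-6-yl)-N-methylbutanamide | CON(C)C(=O)C[C@H](C)c1cc2C=CC(C)(C)Oc2cc1OC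
F5 | step 10 | (S,Z)-1,3-bis(7-methoxy-2,2-dimethyl-2H-chromen-6-yl)but-1-en-1-yl trifluoromethanesulfonate | COc1cc2OC(C)(C)C=Cc2cc1/C(OS(=O)(=O)C(F)(F)F)=C/[C@H](C)c1cc2C=CC(C)(C)Oc2cc1OC
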